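**Assumption:** the methyl-bearing ring B carbon (C4 of 4, C2 of 5–9) is carried as an epimer mixture because it becomes sp2 in 10, and the ligand antipode for step 2 is fixed by a screen.

## Retrosynthetic overview

1. Butenolide last: Pd/Cu Sonogashira coupling and 5-exo-dig lactonisation of an (E)-enynol with (Z)-3-iodobut-2-enoic acid.
2. Side-chain CH2–C(sp2) bond and the E alkene: B-alkyl Suzuki coupling of the hydroborated decalin vinyl diene with a (Z)-2-iodo-enynol.
3. Diene from the ring B ketone (enol triflate, Stille); ketone from a bicyclic enedione by methylation, C6 deoxygenation and trans hydrogenation.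
4. Enedione: ring B is made six-membered by an enantioselective desymmetrising diazoethane ring expansion (1,2-shift) of a cyclopentane-1,3-dione Michael adduct; ring A is then closed by aldol condensation.
5. Ring order: cyclopentanedione → ring B (expansion) → ring A (aldol) → butenolide.

## Route

Step 1
Reactants: 1 2-methylcyclopentane-1,3-dione; 2 pent-1-en-3-one
Product: 3 2-methyl-2-(3-oxopentyl)cyclopentane-1,3-dione
Conditions: H2O, AcOH (cat.), 70 °C
Reagents that add atoms: none
Why: Michael addition of the acidic cyclic 1,3-dione to the vinyl ketone under near-neutral aqueous conditions gives only C-alkylation; the new quaternary carbon is still prochiral.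

Step 2
Reactants: 3 2-methyl-2-(3-oxopentyl)cyclopentane-1,3-dione
Product: 4 (2S)-2,4-dimethyl-2-(3-oxopentyl)cyclohexane-1,3-dione (C4 epimer mixture)
Conditions: CH3CHN2 (1.1 equiv, toluene solution), Sc(OTf)3 (5 mol%), chiral N,N′-dioxide ligand (pipecolic-acid-derived, 2,6-diisopropylanilide arms, 6 mol%, enantiomer giving the 2S dione), CH2Cl2, −78 → −40 °C
Reagents that add atoms: diazoethane CC=[N+]=[N-]
Why: Proposed new method: catalytic enantioselective desymmetrising one-carbon ring expansion of a prochiral 2,2-disubstituted cyclopentane-1,3-dione – the chiral Sc(OTf)3/N,N′-dioxide Lewis acid activates the pro-S ring carbonyl, diazoethane adds to it, and the ring CH2 (not the acyl-bearing quaternary carbon) undergoes the 1,2-shift with loss of N2 (Tiffeneau–Demjanov-type diazoalkane homologation), which makes ring B six-membered, brings in the future C2 methyl and fixes the quaternary centre as S; the new α-methyl shields the expanded carbonyl, and the carbonyl left in the major enantiomer is the one the catalyst disfavours, so over-homologation mainly consumes the minor enantiomer; closest known reactions are Sc(OTf)3-catalysed diazoalkane homologation of cycloalkanones and chiral-Lewis-acid desymmetrising ring expansion of 4-substituted cyclohexanones with diazo esters.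

Step 3
Reactants: 4 (2S)-2,4-dimethyl-2-(3-oxopentyl)cyclohexane-1,3-dione
Product: 5 (8aS)-2,5,8a-trimethyl-3,4,8,8a-tetrahydronaphthalene-1,6(2H,7H)-dione (C2 epimers)
Conditions: (S)-phenylalanine (0.3 equiv), (1S)-camphor-10-sulfonic acid (0.15 equiv), DMF, 50 °C
Reagents that add atoms: none
Why: Amino-acid-catalysed intramolecular aldol condensation (Hajos–Parrish–Eder–Sauer–Wiechert type, second stage of a Robinson annulation) closes ring A: the side-chain enamine attacks ring carbonyl C1 (flanked by CH2) because C3 is shielded by its α-methyl group and this mode is also the one the L-amino acid prefers for the 2S substrate; no stereocentre is formed and the quaternary centre is untouched.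

Step 4
Reactants: 5 (8aS)-2,5,8a-trimethyl-3,4,8,8a-tetrahydronaphthalene-1,6(2H,7H)-dione
Product: 6 (8aS)-2,5,5,8a-tetramethyl-3,5,8,8a-tetrahydronaphthalene-1,6(2H,7H)-dione
Conditions: KOtBu (1.1 equiv), t-BuOH/THF, 0 °C; MeI (1.5 equiv)
Reagents that add atoms: iodomethane CI
Why: Deconjugative α-alkylation of the thermodynamic extended dienolate (γ-deprotonation at C4) puts the second methyl on C5 and moves the alkene to C4=C4a, where it cannot return into conjugation; the hindered tertiary α-H at C2 is removed far more slowly and that centre is lost later anyway.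

Step 5
Reactants: 6 (8aS)-2,5,5,8a-tetramethyl-3,5,8,8a-tetrahydronaphthalene-1,6(2H,7H)-dione
Product: 8 (8aS)-2,5,5,8a-tetramethyl-3,5,6,7,8,8a-hexahydronaphthalen-1(2H)-one, via C6 tosylhydrazone 7 (not isolated)
Conditions: TsNHNH2 (1.05 equiv), EtOH, 50 °C; then catecholborane, CHCl3, 0 °C; NaOAc·3H2O, reflux
Reagents that add atoms: none
Why: Caglioti/Kabalka tosylhydrazone reduction: the hydrazide condenses only with the C6 ketone (one α-CH2) and not with the C1 ketone flanked by a quaternary carbon and a CHMe group; catecholborane reduces C=N, and loss of sulfinate and N2 leaves CH2 without touching the isolated alkene.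

Step 6
Reactants: 8 (8aS)-2,5,5,8a-tetramethyl-3,5,6,7,8,8a-hexahydronaphthalen-1(2H)-one
Product: 9 (4aS,8aS)-2,5,5,8a-tetramethyloctahydronaphthalen-1(2H)-one
Conditions: H2 (3 atm), 10% Pd/C, EtOAc/AcOH, rt
Reagents that add atoms: none
Why: Heterogeneous catalytic hydrogenation delivers H2 to the α face of the C4=C4a alkene, opposite the angular 8a-methyl and the axial 5-methyl group, which sets C4a as S (trans ring fusion).

Step 7
Reactants: 9 (4aS,8aS)-2,5,5,8a-tetramethyloctahydronaphthalen-1(2H)-one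
Product: 10 (4aS,8aS)-2,5,5,8a-tetramethyl-3,4,4a,5,6,7,8,8a-octahydronaphthalen-1-yl trifluoromethanesulfonate
Conditions: KN(SiMe3)2 (1.3 equiv), THF, −78 → 0 °C; PhNTf2, −78 °C → rt
Reagents that add atoms: N-phenylbis(trifluoromethanesulfonimide) O=S(=O)(N(c1ccccc1)S(=O)(=O)C(F)(F)F)C(F)(F)F
Why: Enol triflate formation: C2–H is the only α-hydrogen of the ketone (C8a is quaternary), so the tetrasubstituted C1=C2 enolate forms regiospecifically and is O-triflated.

Step 8
Reactants: 10 (4aS,8aS)-2,5,5,8a-tetramethyl-3,4,4a,5,6,7,8,8a-octahydronaphthalen-1-yl trifluoromethanesulfonate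
Product: 11 (4aS,8aS)-1-ethenyl-2,5,5,8a-tetramethyl-3,4,4a,5,6,7,8,8a-octahydronaphthalene
Conditions: CH2=CHSnBu3 (1.5 equiv), Pd(PPh3)4 (5 mol%), LiCl (3 equiv), THF, reflux
Reagents that add atoms: tributyl(vinyl)stannane C=C[Sn](CCCC)(CCCC)CCCC
Why: Stille coupling of the hindered alkenyl triflate under LiCl-promoted conditions gives the diene with the ring alkene kept in place.

Step 9
Reactants: 12 3-(trimethylsilyl)prop-2-ynal
Product: 13 ethyl (2Z)-2-iodo-5-(trimethylsilyl)pent-2-en-4-ynoate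
Conditions: Ph3P=CHCO2Et, N-iodosuccinimide, CH2Cl2, −20 °C; then 12, rt
Reagents that add atoms: ethyl (triphenylphosphoranylidene)acetate CCOC(=O)C=P(c1ccccc1)(c1ccccc1)c1ccccc1; N-iodosuccinimide O=C1CCC(=O)N1I
Why: Wittig olefination with the α-iodo ylide formed in the flask; as a stabilised ylide it places the alkynyl group trans to the ester, i.e. cis to iodine (Z), and the minor isomer is removed by chromatography.

Step 10
Reactants: 13 ethyl (2Z)-2-iodo-5-(trimethylsilyl)pent-2-en-4-ynoate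
Product: 14 (2Z)-2-iodo-5-(trimethylsilyl)pent-2-en-4-yn-1-ol
Conditions: i-Bu2AlH (2.2 equiv), CH2Cl2, −78 °C
Reagents that add atoms: none
Why: i-Bu2AlH 1,2-reduction of the enoate to the allylic alcohol at low temperature leaves the C–I bond, the alkene geometry and the silyl alkyne intact.

Step 11
Reactants: 11 (4aS,8aS)-1-ethenyl-2,5,5,8a-tetramethyl-3,4,4a,5,6,7,8,8a-octahydronaphthalene; 14 (2Z)-2-iodo-5-(trimethylsilyl)pent-2-en-4-yn-1-ol
Product: 17 (2E)-2-{2-[(4aS,8aS)-2,5,5,8a-tetramethyl-3,4,4a,5,6,7,8,8a-octahydronaphthalen-1-yl]ethyl}pent-2-en-4-yn-1-ol, via B-alkyl-9-BBN adduct 15 (not isolated), via TMS-enynol 16 (not isolated)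
Conditions: 9-BBN dimer, THF, 0 °C → rt; then 14, Pd(dppf)Cl2 (5 mol%), AsPh3, Cs2CO3, DMF/H2O, rt; then K2CO3, MeOH, rt
Reagents that add atoms: none
Why: 9-BBN hydroboration occurs only at the terminal CH2 of the twisted vinyl group (anti-Markovnikov) and B-alkyl Suzuki–Miyaura coupling with the alkenyl iodide proceeds with retention, so the alkyl chain ends up cis to the alkyne (E); methanolysis then removes the silyl group in the same pot.

Step 12
Reactants: 18 but-2-ynoic acid
Product: 19 (2Z)-3-iodobut-2-enoic acid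
Conditions: NaI, AcOH, 115 °C
Reagents that add atoms: sodium iodide [Na+].[I-]
Why: Anti hydroiodination of the ynoic acid (conjugate addition of iodide, then protonation) gives the Z β-iodo acid.

Step 13
Reactants: 17 (2E)-2-{2-[(4aS,8aS)-2,5,5,8a-tetramethyl-3,4,4a,5,6,7,8,8a-octahydronaphthalen-1-yl]ethyl}pent-2-en-4-yn-1-ol; 19 (2Z)-3-iodobut-2-enoic acid
Product: 21 (5Z)-5-{(2E)-3-(hydroxymethyl)-5-[(4aS,8aS)-2,5,5,8a-tetramethyl-3,4,4a,5,6,7,8,8a-octahydronaphthalen-1-yl]pent-2-en-1-ylidene}-4-methylfuran-2(5H)-one, via enynoic acid 20 (not isolated)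
Conditions: Pd(PPh3)2Cl2 (5 mol%), CuI (10 mol%), Et3N, MeCN, rt
Reagents that add atoms: none
Why: Tandem Sonogashira coupling and 5-exo-dig lactonisation: the carboxylate of the Z-enynoic acid adds anti across the metal-activated alkyne, so the ring oxygen and the side chain are cis (Z ylidene); the hydroxyl of the E-enynol cannot reach the alkyne and needs no protection.

## Compound list

1 | 2-methylcyclopentane-1,3-dione | CC1C(=O)CCC1=O | starting material
2 | pent-1-en-3-one (ethyl vinyl ketone) | CCC(=O)C=C | starting material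
3 | 2-methyl-2-(3-oxopentyl)cyclopentane-1,3-dione | CCC(=O)CCC1(C)C(=O)CCC1=O | intermediate
4 | (2S)-2,4-dimethyl-2-(3-oxopentyl)cyclohexane-1,3-dione (C4 epimers) | C[C@]1(CCC(=O)CC)C(=O)CCC(C)C1=O | intermediate
5 | (8aS)-2,5,8a-trimethyl-3,4,8,8a-tetrahydronaphthalene-1,6(2H,7H)-dione (C2 epimers) | CC1CCC2=C(C)C(=O)CC[C@]2(C)C1=O | intermediate
6 | (8aS)-2,5,5,8a-tetramethyl-3,5,8,8a-tetrahydronaphthalene-1,6(2H,7H)-dione | CC1CC=C2C(C)(C)C(=O)CC[C@]2(C)C1=O | intermediate
7 | C6 mono-tosylhydrazone of 6 | CC1CC=C2C(C)(C)C(=NNS(=O)(=O)c3ccc(C)cc3)CC[C@]2(C)C1=O | intermediate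
8 | (8aS)-2,5,5,8a-tetramethyl-3,5,6,7,8,8a-hexahydronaphthalen-1(2H)-one | CC1CC=C2C(C)(C)CCC[C@]2(C)C1=O | intermediate
9 | (4aS,8aS)-2,5,5,8a-tetramethyloctahydronaphthalen-1(2H)-one (C2 epimers) | O=C1C(C)CC[C@H]2C(C)(C)CCC[C@]12C | intermediate
10 | (4aS,8aS)-2,5,5,8a-tetramethyl-3,4,4a,5,6,7,8,8a-octahydronaphthalen-1-yl trifluoromethanesulfonate | O=S(=O)(OC1=C(C)CC[C@H]2C(C)(C)CCC[C@]12C)C(F)(F)F | intermediate
11 | (4aS,8aS)-1-ethenyl-2,5,5,8a-tetramethyl-3,4,4a,5,6,7,8,8a-octahydronaphthalene | C=CC1=C(C)CC[C@H]2C(C)(C)CCC[C@]12C | intermediate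
12 | 3-(trimethylsilyl)prop-2-ynal | C[Si](C)(C)C#CC=O | starting material
13 | ethyl (2Z)-2-iodo-5-(trimethylsilyl)pent-2-en-4-ynoate | CCOC(=O)/C(I)=C/C#C[Si](C)(C)C | intermediate
14 | (2Z)-2-iodo-5-(trimethylsilyl)pent-2-en-4-yn-1-ol | OC/C(I)=C/C#C[Si](C)(C)C | intermediate
15 | 9-{2-[(4aS,8aS)-2,5,5,8a-tetramethyl-3,4,4a,5,6,7,8,8a-octahydronaphthalen-1-yl]ethyl}-9-borabicyclo[3.3.1]nonane | C(CB1C2CCCC1CCC2)C1=C(C)CC[C@H]2C(C)(C)CCC[C@]12C | intermediate
16 | (2E)-2-{2-[(4aS,8aS)-2,5,5,8a-tetramethyl-3,4,4a,5,6,7,8,8a-octahydronaphthalen-1-yl]ethyl}-5-(trimethylsilyl)pent-2-en-4-yn-1-ol | C[Si](C)(C)C#C/C=C(/CO)CCC1=C(C)CC[C@H]2C(C)(C)CCC[C@]12C | intermediate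
17 | (2E)-2-{2-[(4aS,8aS)-2,5,5,8a-tetramethyl-3,4,4a,5,6,7,8,8a-octahydronaphthalen-1-yl]ethyl}pent-2-en-4-yn-1-ol | C#C/C=C(/CO)CCC1=C(C)CC[C@H]2C(C)(C)CCC[C@]12C | intermediate
18 | but-2-ynoic acid | CC#CC(=O)O | starting material
19 | (2Z)-3-iodobut-2-enoic acid | C/C(I)=C/C(=O)O | intermediate
20 | (2Z,6E)-7-(hydroxymethyl)-3-methyl-9-[(4aS,8aS)-2,5,5,8a-tetramethyl-3,4,4a,5,6,7,8,8a-octahydronaphthalen-1-yl]nona-2,6-dien-4-ynoic acid | OC(=O)/C=C(/C)C#C/C=C(/CO)CCC1=C(C)CC[C@H]2C(C)(C)CCC[C@]12C | intermediate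
21 | (5Z)-5-{(2E)-3-(hydroxymethyl)-5-[(4aS,8aS)-2,5,5,8a-tetramethyl-3,4,4a,5,6,7,8,8a-octahydronaphthalen-1-yl]pent-2-en-1-ylidene}-4-methylfuran-2(5H)-one | CC1=CC(=O)O/C1=C\C=C(\CO)CCC1=C(C)CC[C@H]2C(C)(C)CCC[C@]12C | target

## Step count and risks

Total steps: 13. Longest linear sequence: 10 (steps 1–8, 11, 13).

The three steps most likely to fail:

**Step 2 (proposed new method).** Possible failures are homologation of the side-chain ketone, a second insertion at the other ring carbonyl, or low enantioselectivity. The fallback uses known chemistry and sets out from 3. An (S)-phenylalanine/camphor-10-sulfonic acid-catalysed Hajos–Parrish-type aldol condensation (matched enantiomer of the sulfonic acid) closes ring A first and sets the quaternary centre, giving (7aS)-4,7a-dimethyl-2,3,7,7a-tetrahydro-1H-indene-1,5(6H)-dione F1. Its saturated cyclopentanone is then ring-expanded with diazoethane and achiral Sc(OTf)3 (CH2 migrates, the enone carbonyl is inert, and the new α-methyl stops a second insertion). This gives 5, where the route is rejoined.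

**Step 5.** The hydrazide may not fully distinguish the two ketones, or the hindered hydrazone may reduce sluggishly. The fallback sets out from 6. Ethane-1,2-dithiol and BF3·OEt2 thioketalise only the less hindered C6 ketone to give (8aS)-2,5,5,8a-tetramethyl-3,5,8,8a-tetrahydronaphthalene-1,6(2H,7H)-dione 6-(ethane-1,2-diyl dithioketal) F2. Raney Ni in refluxing EtOH then removes sulfur and returns to 8.

**Step 11.** Three operations run in one pot with a hindered homoallylic borane, a free hydroxyl and a base-labile silyl alkyne. The fallback replaces the cross-coupling by an olefination and sets out from 11: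
- 9-BBN followed by NaOH/H2O2 gives 2-[(4aS,8aS)-2,5,5,8a-tetramethyl-3,4,4a,5,6,7,8,8a-octahydronaphthalen-1-yl]ethan-1-ol F3.
- PPh3/I2/imidazole converts it into (4aS,8aS)-1-(2-iodoethyl)-2,5,5,8a-tetramethyl-3,4,4a,5,6,7,8,8a-octahydronaphthalene F4.
- Alkylation of the sodium salt of triethyl phosphonoacetate (NaH, DMF) gives ethyl 2-(diethoxyphosphoryl)-4-[(4aS,8aS)-2,5,5,8a-tetramethyl-3,4,4a,5,6,7,8,8a-octahydronaphthalen-1-yl]butanoate F5.
- Horner–Wadsworth–Emmons olefination of F5 with 12 gives ethyl (2E)-2-{2-[(4aS,8aS)-2,5,5,8a-tetramethyl-3,4,4a,5,6,7,8,8a-octahydronaphthalen-1-yl]ethyl}-5-(trimethylsilyl)pent-2-en-4-ynoate F6 (chain cis to the alkyne; isomers separable).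
- i-Bu2AlH reduction of F6 gives 16, where the route is rejoined; K2CO3/MeOH converts 16 into 17 as in step 11.

## Further compounds

F1 | step 2 | (7aS)-4,7a-dimethyl-2,3,7,7a-tetrahydro-1H-indene-1,5(6H)-dione | CC1=C2CCC(=O)[C@@]2(C)CCC1=O
F2 | step 5 | (8aS)-2,5,5,8a-tetramethyl-3,5,8,8a-tetrahydronaphthalene-1,6(2H,7H)-dione 6-(ethane-1,2-diyl dithioketal) | CC1CC=C2C(C)(C)C3(SCCS3)CC[C@]2(C)C1=O
F3 | step 11 | 2-[(4aS,8aS)-2,5,5,8a-tetramethyl-3,4,4a,5,6,7,8,8a-octahydronaphthalen-1-yl]ethan-1-ol | OCCC1=C(C)CC[C@H]2C(C)(C)CCC[C@]12C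
F4 | step 11 | (4aS,8aS)-1-(2-iodoethyl)-2,5,5,8a-tetramethyl-3,4,4a,5,6,7,8,8a-octahydronaphthalene | ICCC1=C(C)CC[C@H]2C(C)(C)CCC[C@]12C
F5 | step 11 | ethyl 2-(diethoxyphosphoryl)-4-[(4aS,8aS)-2,5,5,8a-tetramethyl-3,4,4a,5,6,7,8,8a-octahydronaphthalen-1-yl]butanoate | CCOC(=O)C(CCC1=C(C)CC[C@H]2C(C)(C)CCC[C@]12C)P(=O)(OCC)OCC
F6 | step 11 | ethyl (2E)-2-{2-[(4aS,8aS)-2,5,5,8a-tetramethyl-3,4,4a,5,6,7,8,8a-octahydronaphthalen-1-yl]ethyl}-5-(trimethylsilyl)pent-2-en-4-ynoate | CCOC(=O)/C(CCC1=C(C)CC[C@H]2C(C)(C)CCC[C@]12C)=C/C#C[Si](C)(C)C
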